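The retrosynthesis first removes the three phenolic MOM groups. It then cuts C3–C4 of ring C (CH2–C=O), which turns the protected flavanone into its isomer, a 2-(1-arylvinyloxy)benzaldehyde. Further cuts are C4–C4a (formyl group), C2=C3 (methylenation of an aryl ester), the O1–C2 acyl bond (ring A phenol plus syringic acid unit) and C6–C1'' (geranyl).
C4 sits on C4a, ortho to O1 on C8a, and C2 carries only O1, ring B and C3. C2=C3 can therefore exist as a 1,1-disubstituted aryl enol ether held next to a formyl C–H, and adding that C–H across C2=C3 makes the C3–C4 bond, ring C and the C2 stereocentre together, without base.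
O1 (on C8a) is para to the geranyl-bearing C6, so ring A is a symmetric 2-geranylphloroglucinol 5-ether with two equivalent free positions. The 6-geranyl (not 8-geranyl) pattern follows from this symmetry.
In the forward direction ring A is protected, geranylated between its two OMOM groups and iodinated, and the ring B acid is esterified onto it. The ester C=O becomes C=CH2, iodine becomes CHO, ring C closes last, and the MOM groups are then removed.
C2 (S) comes from the chiral bisphosphine on rhodium during hydride transfer to the Re face of C2. The 2''E alkene comes with geranyl bromide and is never touched.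
Key step: step 11

Assumption: in step 11 DTBM-SEGPHOS is used as the enantiomer that opens the Re face of C2 (2S product).
Note: geranyl stands for (2E)-3,7-dimethylocta-2,6-dien-1-yl and MOM for CH2OCH3. Flavanone numbering (O1, C2, C3, C4, C4a, C5 to C8, C8a; ring B primed; geranyl doubly primed) is used for all intermediates.

Step 1
Reactants: 1 phloroglucinol (benzene-1,3,5-triol)
Product: 2 3,5-bis(methoxymethoxy)phenol
Conditions: MOMCl (2.0 equiv), i-Pr2NEt (2.2 equiv), DMF, 0 °C to rt; chromatography
Reagents that add atoms: chloromethyl methyl ether (MOMCl), COCCl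
Why: Base-mediated O-alkylation of a phenol with an α-chloro ether (MOM protection) is reliable, and two equivalents of reagent on the threefold-symmetric triol should make the bis-ether the main member of a separable statistical mixture.

Step 2
Reactants: 2 3,5-bis(methoxymethoxy)phenol
Product: 3 [3,5-bis(methoxymethoxy)phenoxy]triisopropylsilane
Conditions: TIPSCl, imidazole, DMF, rt
Reagents that add atoms: chlorotriisopropylsilane (TIPSCl), CC(C)[Si](Cl)(C(C)C)C(C)C
Why: Imidazole-promoted silylation of the remaining phenol is routine, and the bulky, non-coordinating OTIPS group marks the oxygen that becomes O1 and shields its two ortho positions from the next metalation.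

Step 3
Reactants: 3 [3,5-bis(methoxymethoxy)phenoxy]triisopropylsilane; 4 geranyl bromide, (2E)-1-bromo-3,7-dimethylocta-2,6-diene
Product: 6 [4-geranyl-3,5-bis(methoxymethoxy)phenoxy]triisopropylsilane, via aryllithium 5 (not isolated)
Conditions: n-BuLi (1.1 equiv), THF, 0 °C; CuBr·SMe2 (10 mol %), then 4, −78 °C to rt
Reagents that add atoms: none
Why: Directed ortho-metalation takes place at the only position flanked by two chelating OMOM groups (future C6), and copper-assisted SN2 allylation of aryllithium 5 with the primary allylic bromide should transfer the chain with its E geometry intact.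

Step 4
Reactants: 6 [4-geranyl-3,5-bis(methoxymethoxy)phenoxy]triisopropylsilane
Product: 7 4-geranyl-3,5-bis(methoxymethoxy)phenol
Conditions: TBAF, AcOH, THF, 0 °C
Reagents that add atoms: none
Why: Fluoride cleaves the phenolic Si–O bond selectively (silyl ether deprotection), and the acetic acid buffer protonates the phenoxide at once, leaving the MOM acetals and the alkenes untouched.

Step 5
Reactants: 7 4-geranyl-3,5-bis(methoxymethoxy)phenol
Product: 8 4-geranyl-2-iodo-3,5-bis(methoxymethoxy)phenol
Conditions: I2 (1.0 equiv), NaHCO3, THF–H2O, 0 °C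
Reagents that add atoms: iodine, [I][I]
Why: Electrophilic aromatic iodination of a phloroglucinol-type phenol under bicarbonate is far faster than any reaction of iodine with an isolated trisubstituted alkene, and because the para position is blocked and the two ortho positions are equivalent, one equivalent should give a single mono-iodide.

Step 6
Reactants: 9 methyl syringate (methyl 4-hydroxy-3,5-dimethoxybenzoate)
Product: 10 methyl 3,5-dimethoxy-4-(methoxymethoxy)benzoate
Conditions: MOMCl (1.5 equiv), i-Pr2NEt, CH2Cl2, 0 to 40 °C
Reagents that add atoms: chloromethyl methyl ether (MOMCl), COCCl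
Why: MOM protection of the single phenol is standard O-alkylation and gives ring B the same protecting group as ring A, so that one final operation frees all three phenols.

Step 7
Reactants: 10 methyl 3,5-dimethoxy-4-(methoxymethoxy)benzoate
Product: 12 3,5-dimethoxy-4-(methoxymethoxy)benzoic acid, via lithium carboxylate 11 (not isolated)
Conditions: LiOH, THF–MeOH–H2O, 40 °C; then dilute aq. HCl to pH 4, 0 °C
Reagents that add atoms: lithium hydroxide, [Li+].[OH-]
Why: Saponification of a methyl benzoate is unproblematic, and the aryl MOM ether is stable to base and to the brief cold acidification.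

Step 8
Reactants: 8 4-geranyl-2-iodo-3,5-bis(methoxymethoxy)phenol; 12 3,5-dimethoxy-4-(methoxymethoxy)benzoic acid
Product: 13 4-geranyl-2-iodo-3,5-bis(methoxymethoxy)phenyl 3,5-dimethoxy-4-(methoxymethoxy)benzoate
Conditions: dicyclohexylcarbodiimide, DMAP (10 mol %), CH2Cl2, 0 °C to rt
Reagents that add atoms: none
Why: Steglich esterification joins rings A and B through the future O1–C2 bond under neutral conditions that all acetals, the iodide and the alkenes tolerate.

Step 9
Reactants: 13 4-geranyl-2-iodo-3,5-bis(methoxymethoxy)phenyl 3,5-dimethoxy-4-(methoxymethoxy)benzoate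
Product: 14 2-geranyl-4-iodo-1,3-bis(methoxymethoxy)-5-({1-[3,5-dimethoxy-4-(methoxymethoxy)phenyl]ethenyl}oxy)benzene
Conditions: Cp2TiMe2 (2.5 equiv), toluene, 75 °C, dark; filtration through basic alumina
Reagents that add atoms: dimethyltitanocene (Cp2TiMe2), C[Ti+2]C.c1cc[cH-]c1.c1cc[cH-]c1
Why: In the Petasis methylenation, thermolysis of Cp2TiMe2 gives the titanium methylidene, which converts aryl benzoates into 1-aryloxy-1-arylethenes by [2+2] addition to C=O and cycloreversion, and these non-acidic conditions spare the MOM acetals, the aryl iodide and the trisubstituted alkenes while bringing in C3.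

Step 10
Reactants: 14 2-geranyl-4-iodo-1,3-bis(methoxymethoxy)-5-({1-[3,5-dimethoxy-4-(methoxymethoxy)phenyl]ethenyl}oxy)benzene
Product: 17 3-geranyl-2,4-bis(methoxymethoxy)-6-({1-[3,5-dimethoxy-4-(methoxymethoxy)phenyl]ethenyl}oxy)benzaldehyde, via aryllithium 15 (not isolated), via lithium hemiaminolate 16 (not isolated)
Conditions: n-BuLi (1.05 equiv), THF, −78 °C, 10 min; DMF (3 equiv), −78 to 0 °C; H2O
Reagents that add atoms: N,N-dimethylformamide (DMF), CN(C)C=O
Why: Iodine–lithium exchange at −78 °C is faster than any attack of n-BuLi on the enol ether, and trapping of aryllithium 15 with DMF (Bouveault-type formylation) gives hemiaminolate 16, which collapses to the aldehyde on a neutral aqueous quench that the acid-labile enol ether tolerates.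

Step 11
Reactants: 17 3-geranyl-2,4-bis(methoxymethoxy)-6-({1-[3,5-dimethoxy-4-(methoxymethoxy)phenyl]ethenyl}oxy)benzaldehyde
Product: 18 (2S)-6-geranyl-5,7-bis(methoxymethoxy)-2-[3,5-dimethoxy-4-(methoxymethoxy)phenyl]chroman-4-one
Conditions: [Rh(cod)Cl]2 (2.5 mol %), DTBM-SEGPHOS (5 mol %, the enantiomer that gives 2S), NaB[3,5-(CF3)2C6H3]4 (5 mol %), 4 Å molecular sieves, 1,4-dioxane, 80 °C, Ar
Reagents that add atoms: none
Why: Proposed new method: the cationic monovalent rhodium bisphosphine complex should add oxidatively into the formyl C–H bond of 17 while the ortho 1-arylvinyl ether binds as the chelating π-ligand, transfer the hydride to C2 to give a seven-membered acyl(alkyl)rhodacycle with the metal on the primary carbon C3, and then form the C3–C4 bond by reductive elimination, so that 17 isomerises to 18 with no by-product and no base. The closest known reaction type is the endo- and enantioselective rhodium-catalysed intramolecular hydroacylation of 1,1-disubstituted alkenes in ortho-allylbenzaldehydes (to 3-substituted tetralones) and in 2-(1-substituted vinyl)benzaldehydes (to 3-substituted indanones); new here is the oxygen atom O1 in the tether, which makes the alkene an aryl enol ether. Ring C closes in a formal 6-endo-trig mode, the acyl carbon C4 bonding to the terminal alkene carbon C3. The one new stereocentre, C2, is set in the hydride transfer by the axially chiral ligand, whose aryl quadrants must leave the Re face of C2 open to the rhodium hydride so that (2S) results. The step needs endo over exo insertion (exo would give a 2-aryl-2-methylbenzofuran-3-one), which the reluctance of rhodium to form a tertiary benzylic alkyl and a quaternary carbon secures, and it needs the geranyl alkenes to stay out, which their trisubstitution and their position meta to the formyl group (no chelate possible) secure. Decarbonylation is countered by the chelating alkene and the flanking C5 OMOM oxygen, alkene isomerisation is impossible because C2 carries no allylic hydrogen, and β-aryloxide elimination from the rhodacycle is unproductive and reversible since the phenoxide stays tethered ortho to the acyl group.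

Step 12
Reactants: 18 (2S)-6-geranyl-5,7-bis(methoxymethoxy)-2-[3,5-dimethoxy-4-(methoxymethoxy)phenyl]chroman-4-one
Product: 19 (2S)-6-geranyl-5,7-dihydroxy-2-(4-hydroxy-3,5-dimethoxyphenyl)chroman-4-one (CNP0372687.1)
Conditions: HCl (cat., 0.3 mol/L in MeOH), 35 °C, stopped at full conversion; pH 7 buffer
Reagents that add atoms: none
Why: Acid-catalysed transacetalisation of the three aryl MOM ethers to methanol is the standard release of prenylated and geranylated polyphenols, and short exposure to dilute acid at mild temperature with no base present should leave the geranyl alkenes and the C2 configuration unchanged.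

Compound list
1 | phloroglucinol | Oc1cc(O)cc(O)c1 | starting material
2 | 3,5-bis(methoxymethoxy)phenol | COCOc1cc(O)cc(OCOC)c1 | intermediate
3 | [3,5-bis(methoxymethoxy)phenoxy]triisopropylsilane | COCOc1cc(OCOC)cc(O[Si](C(C)C)(C(C)C)C(C)C)c1 | intermediate
4 | geranyl bromide | BrC/C=C(\C)CCC=C(C)C | starting material
5 | {2,6-bis(methoxymethoxy)-4-[(triisopropylsilyl)oxy]phenyl}lithium | [Li]c1c(OCOC)cc(O[Si](C(C)C)(C(C)C)C(C)C)cc1OCOC | intermediate
6 | [4-geranyl-3,5-bis(methoxymethoxy)phenoxy]triisopropylsilane | COCOc1cc(O[Si](C(C)C)(C(C)C)C(C)C)cc(OCOC)c1C/C=C(\C)CCC=C(C)C | intermediate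
7 | 4-geranyl-3,5-bis(methoxymethoxy)phenol | COCOc1cc(O)cc(OCOC)c1C/C=C(\C)CCC=C(C)C | intermediate
8 | 4-geranyl-2-iodo-3,5-bis(methoxymethoxy)phenol | COCOc1cc(O)c(I)c(OCOC)c1C/C=C(\C)CCC=C(C)C | intermediate
9 | methyl syringate | COC(=O)c1cc(OC)c(O)c(OC)c1 | starting material
10 | methyl 3,5-dimethoxy-4-(methoxymethoxy)benzoate | COCOc1c(OC)cc(C(=O)OC)cc1OC | intermediate
11 | lithium 3,5-dimethoxy-4-(methoxymethoxy)benzoate | COCOc1c(OC)cc(C(=O)[O-])cc1OC.[Li+] | intermediate
12 | 3,5-dimethoxy-4-(methoxymethoxy)benzoic acid | COCOc1c(OC)cc(C(=O)O)cc1OC | intermediate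
13 | 4-geranyl-2-iodo-3,5-bis(methoxymethoxy)phenyl 3,5-dimethoxy-4-(methoxymethoxy)benzoate | COCOc1c(OC)cc(C(=O)Oc2cc(OCOC)c(C/C=C(\C)CCC=C(C)C)c(OCOC)c2I)cc1OC | intermediate
14 | 2-geranyl-4-iodo-1,3-bis(methoxymethoxy)-5-({1-[3,5-dimethoxy-4-(methoxymethoxy)phenyl]ethenyl}oxy)benzene | COCOc1c(OC)cc(C(=C)Oc2cc(OCOC)c(C/C=C(\C)CCC=C(C)C)c(OCOC)c2I)cc1OC | intermediate
15 | aryllithium from 14 (Li in place of iodine) | COCOc1c(OC)cc(C(=C)Oc2cc(OCOC)c(C/C=C(\C)CCC=C(C)C)c(OCOC)c2[Li])cc1OC | intermediate
16 | lithium hemiaminolate, DMF adduct of 15 (racemic at the carbinol carbon) | COCOc1c(OC)cc(C(=C)Oc2cc(OCOC)c(C/C=C(\C)CCC=C(C)C)c(OCOC)c2C([O-])N(C)C)cc1OC.[Li+] | intermediate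
17 | 3-geranyl-2,4-bis(methoxymethoxy)-6-({1-[3,5-dimethoxy-4-(methoxymethoxy)phenyl]ethenyl}oxy)benzaldehyde | COCOc1c(OC)cc(C(=C)Oc2cc(OCOC)c(C/C=C(\C)CCC=C(C)C)c(OCOC)c2C=O)cc1OC | intermediate
18 | (2S)-6-geranyl-5,7-bis(methoxymethoxy)-2-[3,5-dimethoxy-4-(methoxymethoxy)phenyl]chroman-4-one | COCOc1c(OC)cc([C@@H]2CC(=O)c3c(cc(OCOC)c(C/C=C(\C)CCC=C(C)C)c3OCOC)O2)cc1OC | intermediate
19 | (2S)-6-geranyl-5,7-dihydroxy-2-(4-hydroxy-3,5-dimethoxyphenyl)chroman-4-one | COc1cc([C@@H]2CC(=O)c3c(cc(O)c(C/C=C(\C)CCC=C(C)C)c3O)O2)cc(OC)c1O | target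

Total step count: 12. Longest linear sequence: 10 (steps 1 to 5 and 8 to 12).

Steps most likely to fail

Step 11. The acylrhodium hydride of the hindered, electron-rich aldehyde may lose CO before insertion. Insertion may go the exo way. The cationic metal may act only as a Lewis acid and trigger aldol-type closure of the enol ether onto the aldehyde. Facial selectivity at C2 may also be poor.
The fallback sets out from 8 and comes back at 18, using known chemistry only.
- Syringaldehyde is protected (MOMCl, i-Pr2NEt, CH2Cl2) to give 3,5-dimethoxy-4-(methoxymethoxy)benzaldehyde F1.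
- F1 is homologated with the Ohira–Bestmann reagent (K2CO3, MeOH) to 5-ethynyl-1,3-dimethoxy-2-(methoxymethoxy)benzene F2.
- Carbonylative Sonogashira coupling of 8 with F2 (PdCl2(PPh3)2, CO 1 atm, Et2NH, 40 to 60 °C) should pass through the 2-hydroxyaryl alkynyl ketone F3. This closes in the same flask by amine-mediated 6-endo addition of the phenol to give the tris-MOM flavone F4.
- Copper hydride asymmetric conjugate reduction of F4 then gives 18. The conditions are Cu(OAc)2, DTBM-SEGPHOS (the enantiomer that gives 2S), (EtO)2MeSiH, t-BuOH, toluene, 0 °C. This reaction type is established for 2-substituted chromones and is inert to isolated alkenes.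

Step 5. Electrophilic iodine may attack the trisubstituted alkenes of the geranyl chain, or a second iodination of the ring may occur.
The fallback sets out from 7 and comes back at 8. It replaces electrophilic substitution by directed metalation with an iodine donor that does not touch alkenes.
- Phenol 7 is converted with ethyl vinyl ether and PPTS (CH2Cl2, rt) into the 1-ethoxyethyl ether F5.
- n-BuLi (THF, 0 °C) metalates the position between the OMOM and the acetal oxygen to give the aryllithium F6.
- 1,2-Diiodoethane (−78 °C) converts F6 into the iodo 1-ethoxyethyl ether F7.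
- PPTS in MeOH at rt removes the more labile acetal while keeping both MOM groups, giving 8.

Step 12. The freed C5 or C7 hydroxyl may add to the C2''=C3'' alkene under acid (chroman formation). The C2 configuration may also erode through reversible opening of ring C, assisted by the freed 4'-hydroxyl.
The fallback sets out from 18 and comes back at 19. It replaces Brønsted acidolysis by a two-stage, non-protic exchange of acetal for silyl ether.
- TMSOTf and 2,2'-bipyridyl (MeCN, 0 °C) should convert the three aryl MOM ethers into the tris(trimethylsilyl) ether F8.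
- F8 is hydrolysed with water at pH 7 and rt to give 19.

Further compounds
F1 | step 11 | 3,5-dimethoxy-4-(methoxymethoxy)benzaldehyde | COCOc1c(OC)cc(C=O)cc1OC
F2 | step 11 | 5-ethynyl-1,3-dimethoxy-2-(methoxymethoxy)benzene | COCOc1c(OC)cc(C#C)cc1OC
F3 | step 11 | 1-[3-geranyl-6-hydroxy-2,4-bis(methoxymethoxy)phenyl]-3-[3,5-dimethoxy-4-(methoxymethoxy)phenyl]prop-2-yn-1-one | COCOc1c(OC)cc(C#CC(=O)c2c(O)cc(OCOC)c(C/C=C(\C)CCC=C(C)C)c2OCOC)cc1OC
F4 | step 11 | 6-geranyl-5,7-bis(methoxymethoxy)-2-[3,5-dimethoxy-4-(methoxymethoxy)phenyl]-4H-chromen-4-one | COCOc1c(OC)cc(-c2cc(=O)c3c(cc(OCOC)c(C/C=C(\C)CCC=C(C)C)c3OCOC)o2)cc1OC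
F5 | step 5 | 5-(1-ethoxyethoxy)-2-geranyl-1,3-bis(methoxymethoxy)benzene (racemic acetal carbon) | CCOC(C)Oc1cc(OCOC)c(C/C=C(\C)CCC=C(C)C)c(OCOC)c1
F6 | step 5 | [6-(1-ethoxyethoxy)-3-geranyl-2,4-bis(methoxymethoxy)phenyl]lithium | CCOC(C)Oc1cc(OCOC)c(C/C=C(\C)CCC=C(C)C)c(OCOC)c1[Li]
F7 | step 5 | 1-(1-ethoxyethoxy)-4-geranyl-2-iodo-3,5-bis(methoxymethoxy)benzene | CCOC(C)Oc1cc(OCOC)c(C/C=C(\C)CCC=C(C)C)c(OCOC)c1I
F8 | step 12 | (2S)-6-geranyl-5,7-bis(trimethylsilyloxy)-2-[3,5-dimethoxy-4-(trimethylsilyloxy)phenyl]chroman-4-one | COc1cc([C@@H]2CC(=O)c3c(cc(O[Si](C)(C)C)c(C/C=C(\C)CCC=C(C)C)c3O[Si](C)(C)C)O2)cc(OC)c1O[Si](C)(C)C
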